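## Structural features

The target is an isocoumarin (1H-isochromen-1-one): benzene ring A is fused to pyranone ring B, with an n-pentyl chain on C3, a free hydroxyl on C6 and an aryl ether oxygen on C8. That oxygen is bound to C5' of ring C, a 2',4'-dihydroxy-6'-pentylbenzoic acid (C1' carries the carboxyl group, C3' is the only ring C carbon with hydrogen). Ring C therefore has four contiguous substituents: C4'–OH, C5'–O, C6'–pentyl and C1'–CO2H. The target has no stereocentre; the only one in the route, C3 of the saturated lactone, is carried as a racemate and later removed. The fragile groups are the enol lactone of ring B (nucleophiles, hydrogenation), the ortho-hydroxybenzoic acid of ring C (loss of CO2 on heating or in strong acid), both electron-rich rings (electrophilic halogenation, oxidation) and the benzylic CH2 groups. The real difficulty is regiochemical: ring A needs the carbonyl carbon C1 on C8a, between the ether-bearing C8 and the C4-bearing C4a; the diaryl ether joins two hindered carbons; and the carboxyl must sit on C1' and not on C3'. The key step uses the C8–C8a–C4a triad: an iodide on C8a with the ether on C8 and hydrogen on C4a is the ipso/ortho pattern of palladium/norbornene catalysis, so C4 (with C3 and its chain) and C1 can be attached in one operation.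

## Logic of the disconnections

19 to 18. The three phenolic O–H bonds are traced back to three O–CH3 bonds. Methyl is used on all three oxygens because it has no weak benzylic C–H bond, survives base, palladium and chlorite, and leaves as a poor alkylating agent that should not attack ring C. The gain is that every earlier compound is a neutral ether with no free phenol. The demand is an ether cleavage that spares the lactone and the diaryl ether and does not cost the carboxyl group.

18 to 15 (through 17 and 16). The bond between C1' and the carboxyl carbon is cut. C1' is para to the C4' oxygen and ortho to the C2' oxygen, and ring C is the only ring without an acceptor, so a weak carbon electrophile should choose it. The gain is that ring C of every earlier compound is a plain resorcinol ether with no carbonyl group to disturb the organometallic steps. The demand is that formylation tells C1' from C3', ring C from ring A, and both from C4.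

15 to 13 (through 14). The C3=C4 double bond is traced back to the saturated lactone. In the forward sense the O2–C3 bond is broken (13 to 14) and re-formed with loss of two hydrogens (14 to 15). The cut is placed there because the C4–H bonds are the only acidic C–H bonds of 13, so a base finds them unaided, whereas a radical or hydride abstractor would have to choose between C4 and the benzylic CH2 of the ring C chain. The gain is that the key step may deliver the saturated lactone that an epoxide naturally gives. The demand is a 6-endo oxidative closure of 14.

13 to 10, 11 and 12. Three bonds are cut at once: C4a–C4, C8a–C1 and C1–O2. This removes ring B, the chain and the carbonyl carbon and leaves a diaryl ether iodide, a terminal epoxide and a one-carbon gas. The cut is made there because C8a sits between one substituted and one unsubstituted ortho carbon. The demand is strict ordering in the forward step: ortho alkylation first, carbonylation second.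

10 to 7 (through 9 and 8). The C8a–I bond is traced to C–N and then to a nitro group. The nitro group is what allows the diaryl ether to be made, and it marks the carbon that later becomes C8a. The demand is a diazonium that cannot arylate ring C, which is met because both ring C carbons next to the ether oxygen are substituted.

7 to 5 and 6. The diaryl ether C8–O bond is cut. The hindered phenol oxygen of ring C is a good nucleophile and the carbon of ring A is activated by the ortho nitro group, so the most crowded bond of the target is made by addition–elimination on two simple benzenes. The demand is only that fluoride, not the para methoxy group, is displaced.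

5 to 1 (through 4, 3 and 2). The C5'–O bond is traced to a C5'–CHO bond and this to C5'–H. The carbon next to the pentyl chain is the preferred site of electrophilic formylation in 1, and oxidative rearrangement turns the formyl group into the phenol. The gain is a catalogue starting material. The demand is the site selectivity of the formylation.

## Other disconnections considered

Alternative 1: The cut runs through ring C at C1'–C6' and C2'–C3', so ring C is assembled last on a finished isocoumarin. Dibenzyl malonate A1 would add in Michael fashion to the α-aryloxy enone A2 (C1'–C6'). The methyl ketone enolate of the adduct would then close onto one ester (C2'–C3', Claisen type) under KOtBu to give the cyclohexane-1,3-dione A3. Dehydrogenation of A3 to the resorcylate A7 and hydrogenolysis of both benzyl groups would finish the synthesis.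
- In its favour: the carboxyl carbon arrives with the ring at a position that cannot be mistaken, which is better than the chosen plan, where C1' has to be picked out by an electrophile. The chemistry is anionic, metal-free and of a long-established type, which is also better than a key step without direct precedent.
- Against it here: A2 is a trisubstituted enone whose α-oxygen donates into the acceptor, so conjugate addition should be slower than with an unsubstituted enone. The alkoxide base can open the enol lactone of ring B. A3 needs an oxidation (halogenation and loss of hydrogen halide) that must leave C4 and ring A alone. A2 has to be made from the peri-hydroxy isocoumarin A4, whose hydroxyl is hydrogen-bonded to the lactone carbonyl and hindered.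
- Comparison: on structure the two plans mirror each other (ring C built on rings A and B, against ring B built on rings A and C). On mechanism the alternative is the more conventional. On step economy it is probably no shorter and likely longer, because A4 must first be built with its own regiochemical problem at C8a, whereas the chosen plan buys rings A and C as simple benzenes.

Alternative 2: The cut is again in ring C, at C5'–C6' and C1'–C2'. The forward key step is a thermal (4+2) cycloaddition of the electron-rich diene A5 with benzyl oct-2-ynoate A6. The nucleophilic diene terminus carrying the aryloxy group bonds to the β-carbon of the ynoate, and loss of methanol from the adduct would give the aromatic resorcylate A7 directly.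
- In its favour: ring C arrives aromatic, fully substituted and with the carboxyl in place, so a single hydrogenolysis remains. That ending is shorter than the three steps the chosen plan needs after ring B is complete. The regiochemistry is fixed by the polarity of both partners, which is at least the equal of the chosen plan.
- Against it here: A5 must be made from A4 by O-alkylation with a γ-halo-β-keto ester and two enol silylations with strong base next to an electrophilic lactone. Dienes of this kind with a substituent on the terminal carbon reach the s-cis conformation with difficulty and are sensitive to moisture and heat. A6, a β-alkyl ynoate, is a sluggish dienophile, so the temperature needed may exceed what A5 tolerates.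
- Comparison: the alternative is about equal in the bond count of the key step (two C–C bonds and one ring, against three bonds and one ring). It is better in endgame length and in precedent for the reaction type. It is worse in the stability of its key intermediate and in total length, since A4 again has to be prepared first.

Alternative 3: Ring A is cut at C6–C7, C8–C8a and C5–C6. Heating 3-methylcyclobut-2-en-1-one A8 with the aryl ethynyl ether A9 should open the cyclobutenone to a vinylketene, which adds to the ynol ether in a (2+2) sense. Ring opening and six-electron closure of the resulting dienylketene would give the phenol A10, with the hydroxyl at C6, the ring C ether at C8 and a methyl group as the future C4.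
- In its favour: the hindered diaryl ether oxygen is carried in on the alkyne and never has to be made by substitution at an aromatic carbon, which is equal to or better than the three-step nitro route of the chosen plan. The regiochemistry follows from the polarity of ketene and ynol ether. The reaction type is established for alkoxyalkynes, so on certainty of the key step it is better.
- Against it here: A10 still lacks C1, C3 and the pentyl chain. C8a, the most hindered ring position (between the methyl and the aryloxy group), would have to be acylated in competition with C5 and C7. The methyl group would then have to be metalated laterally and acylated with a six-carbon unit, and the keto acid cyclised. A8 is volatile and needs a multistep preparation, and A9 needs a two- or three-step alkynylation of a hindered phenol.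
- Comparison: the chosen plan installs C4, C3 with its chain and C1 in one operation on an aryl iodide; alternative 3 spends at least five further steps on the same atoms. The ring C carboxylation problem is the same in both (equal on that point). Overall this key step is mechanistically the safest of the four and the poorest in step economy.

Key step: step 6

Remark on the chemistry: the target is achiral, so racemic 11 is used and C3 of 13 stays racemic until step 7 removes it. All three phenols are carried as methyl ethers; benzylic ethers would add weak C–H bonds and could transfer benzyl cations to ring C during Lewis-acid cleavage.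

## Route

Step 1
Reactants: 1 1,3-dimethoxy-5-pentylbenzene (olivetol dimethyl ether)
Product: 3 2,4-dimethoxy-6-pentylbenzaldehyde, via aryl iminium chloride 2 (not isolated)
Conditions: POCl3 (1.5 equiv), DMF, 0 → 60 °C; then H2O
Reagents that add atoms: N,N-dimethylformamide, CN(C)C=O (formyl carbon); water, O (carbonyl oxygen); POCl3, O=P(Cl)(Cl)Cl (chloride counter-ion of 2 only)
Why: Vilsmeier–Haack formylation; in 5-alkylresorcinol dimethyl ethers the bulky chloroiminium electrophile should attack the carbon para to one methoxy group and next to the alkyl chain rather than the more crowded carbon between the two methoxy groups. Hydrolysis of iminium salt 2 releases the aldehyde.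

Step 2
Reactants: 3 2,4-dimethoxy-6-pentylbenzaldehyde
Product: 5 2,4-dimethoxy-6-pentylphenol, via aryl formate 4 (not isolated)
Conditions: mCPBA, CH2Cl2, 0 → 20 °C; then K2CO3 (cat.), MeOH, 20 °C
Reagents that add atoms: 3-chloroperoxybenzoic acid (mCPBA), O=C(OO)c1cccc(Cl)c1
Why: Dakin oxidation in two stages: Baeyer–Villiger insertion with migration of the electron-rich aryl group (preferred over hydride) gives formate 4, and base-catalysed methanolysis frees the phenol. The ethers and the chain are inert.

Step 3
Reactants: 5 2,4-dimethoxy-6-pentylphenol; 6 3-fluoro-4-nitroanisole
Product: 7 1,5-dimethoxy-2-(5-methoxy-2-nitrophenoxy)-3-pentylbenzene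
Conditions: K2CO3, DMF, 90 °C, N2
Reagents that add atoms: none
Why: Nucleophilic aromatic substitution through a Meisenheimer adduct; fluoride ortho to the nitro group is the best leaving group for this addition-limited mechanism and should compensate for the hindered phenoxide, while the methoxy group para to the nitro group is not displaced. Air is excluded because the electron-rich phenoxide is oxidisable.

Step 4
Reactants: 7 1,5-dimethoxy-2-(5-methoxy-2-nitrophenoxy)-3-pentylbenzene
Product: 8 2-(2,4-dimethoxy-6-pentylphenoxy)-4-methoxyaniline
Conditions: H2 (1 atm), Pd/C (10 wt%), EtOAc/EtOH, 20 °C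
Reagents that add atoms: none
Why: Catalytic hydrogenation of a nitroarene to the aniline; the substrate has no hydrogenolysable group, since methyl ethers and the diaryl ether are stable under these conditions.

Step 5
Reactants: 8 2-(2,4-dimethoxy-6-pentylphenoxy)-4-methoxyaniline
Product: 10 2-(2-iodo-5-methoxyphenoxy)-1,5-dimethoxy-3-pentylbenzene, via arenediazonium tosylate 9 (not isolated)
Conditions: p-TsOH·H2O (3 equiv), NaNO2 (2 equiv), KI (2.5 equiv), MeCN/H2O, 10 → 20 °C
Reagents that add atoms: potassium iodide, [K+].[I-]; sodium nitrite, [Na+].[O-]N=O, and 4-methylbenzenesulfonic acid, Cc1ccc(S(=O)(=O)O)cc1 (second nitrogen and counter-ion of 9 only)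
Why: Sandmeyer-type iodination (diazotisation, then iodide without copper); the tosylate salt of an electron-rich diazonium is stable enough to be formed and consumed in one flask. Both ring C carbons next to the ether oxygen are substituted, so the aryl radical or cation cannot close onto ring C.

Step 6
Reactants: 10 2-(2-iodo-5-methoxyphenoxy)-1,5-dimethoxy-3-pentylbenzene; 11 2-pentyloxirane (racemic); 12 carbon monoxide
Product: 13 8-(2,4-dimethoxy-6-pentylphenoxy)-6-methoxy-3-pentyl-3,4-dihydro-1H-isochromen-1-one (racemic)
Conditions: Pd(OAc)2 (10 mol%), P(2-furyl)3 (25 mol%), norbornene (2 equiv), Cs2CO3 (2.5 equiv), 11 (3 equiv), CO (ca. 0.1 atm in N2), MeCN, 80 °C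
Reagents that add atoms: none
Why: Proposed new method: Zerovalent palladium should insert into the C–I bond of 10, norbornene should insert into the aryl–palladium bond, and carbonate-assisted palladation of the single free ortho C–H should give the five-membered aryl–norbornyl palladacycle of divalent palladium, which attacks the CH2 terminus of 11 (formal oxidative addition to tetravalent palladium, then C(sp2)–C(sp3) reductive elimination) to form C4a–C4 and leave a caesium alkoxide on the secondary carbon. With both ortho positions filled, β-carbon elimination expels norbornene, carbon monoxide inserts into the C8a–Pd bond (C8a–C1), and the tethered alkoxide attacks the acylpalladium (C1–O2), closing ring B as a six-membered lactone by intramolecular acyl substitution (6-exo-trig at the acyl carbon) and returning zerovalent palladium. The closest known reaction types are the Catellani ortho-alkylation of aryl iodides with terminal epoxides that ends in C–O bond formation or a Heck reaction, and the palladium-catalysed alkoxycarbonylative lactonisation of aryl halides carrying a hydroxyalkyl chain; joining them in one catalytic cycle is the untested part. The new stereocentre C3 is taken over unchanged from racemic 11, because the C–O bond at the substituted epoxide carbon is never broken, so 13 is racemic, which does not matter since step 7 removes the centre. Site selectivity needs no control beyond the substrate: ring A has only one ortho C–H, and ring C cannot be palladated next to the ether oxygen because both of those carbons are substituted. The selectivity that has to be won is the order of events, norbornene insertion and alkylation before any carbon monoxide insertion: the ortho aryloxy group speeds norbornene insertion and later its extrusion, norbornene is in excess, and carbon monoxide is held near a tenth of an atmosphere so that it meets mainly the norbornene-free arylpalladium species formed at the end. Direct C–O reductive elimination to a dihydrobenzofuran should be slower than carbon monoxide insertion with the small, π-acidic phosphine chosen.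

Step 7
Reactants: 13 8-(2,4-dimethoxy-6-pentylphenoxy)-6-methoxy-3-pentyl-3,4-dihydro-1H-isochromen-1-one (racemic)
Product: 14 2-(2,4-dimethoxy-6-pentylphenoxy)-6-[(1E)-hept-1-en-1-yl]-4-methoxybenzoic acid
Conditions: LiN(iPr)2 (2.2 equiv), THF, −78 → 0 °C; then 1 M HCl
Reagents that add atoms: none
Why: E1cB ring opening, the known base-induced conversion of 3,4-dihydroisocoumarins into 2-alkenylbenzoic acids: the C4–H bonds are benzylic and ortho to the lactone carbonyl, so lateral deprotonation gives an extended enolate that expels the carboxylate from C3 and forms the conjugated E-alkene. No other C–H in 13 is comparably acidic, so the benzylic CH2 of the ring C chain and the methyl ethers stay untouched, and the racemic stereocentre disappears.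

Step 8
Reactants: 14 2-(2,4-dimethoxy-6-pentylphenoxy)-6-[(1E)-hept-1-en-1-yl]-4-methoxybenzoic acid
Product: 15 8-(2,4-dimethoxy-6-pentylphenoxy)-6-methoxy-3-pentyl-1H-isochromen-1-one
Conditions: PdCl2(MeCN)2 (10 mol%), 1,4-benzoquinone (1.5 equiv), Na2CO3 (0.2 equiv), THF, 50 °C
Reagents that add atoms: none
Why: Wacker-type intramolecular acyloxypalladation by divalent palladium, β-hydride elimination and reoxidation of zerovalent palladium by benzoquinone, a known way from 2-(alk-1-enyl)benzoic acids to 3-substituted isocoumarins. Attack of the carboxylate on the alkene carbon remote from ring A (6-endo) places palladium on the benzylic carbon C4, and loss of the C3 hydrogen then gives the conjugated pyranone.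

Step 9
Reactants: 15 8-(2,4-dimethoxy-6-pentylphenoxy)-6-methoxy-3-pentyl-1H-isochromen-1-one
Product: 17 4,6-dimethoxy-3-[(6-methoxy-1-oxo-3-pentyl-1H-isochromen-8-yl)oxy]-2-pentylbenzaldehyde, via ring C iminium chloride 16 (not isolated)
Conditions: POCl3 (3 equiv), DMF, 0 → 70 °C; then H2O
Reagents that add atoms: N,N-dimethylformamide, CN(C)C=O (formyl carbon); water, O (carbonyl oxygen); POCl3, O=P(Cl)(Cl)Cl (chloride counter-ion of 16 only)
Why: Vilsmeier–Haack formylation; ring C is the only ring without an acceptor, and its C1' (para to one methoxy group, next to the pentyl chain) has the same environment as the carbon formylated in step 1. Ring A is deactivated by the lactone carbonyl, and the weak chloroiminium electrophile should not attack the enol-lactone carbon C4.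

Step 10
Reactants: 17 4,6-dimethoxy-3-[(6-methoxy-1-oxo-3-pentyl-1H-isochromen-8-yl)oxy]-2-pentylbenzaldehyde
Product: 18 4,6-dimethoxy-3-[(6-methoxy-1-oxo-3-pentyl-1H-isochromen-8-yl)oxy]-2-pentylbenzoic acid
Conditions: NaClO2, NaH2PO4, 2-methylbut-2-ene, t-BuOH/THF/H2O, 20 °C
Reagents that add atoms: sodium chlorite, [Na+].[O-]Cl=O
Why: Pinnick oxidation; chlorous acid converts even a hindered aryl aldehyde into the acid. The alkene scavenger removes hypochlorous acid before it can chlorinate the electron-rich rings or add to C3=C4.

Step 11
Reactants: 18 4,6-dimethoxy-3-[(6-methoxy-1-oxo-3-pentyl-1H-isochromen-8-yl)oxy]-2-pentylbenzoic acid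
Product: 19 4,6-dihydroxy-3-[(6-hydroxy-1-oxo-3-pentyl-1H-isochromen-8-yl)oxy]-2-pentylbenzoic acid (CNP0439913.0)
Conditions: BBr3 (8 equiv), CH2Cl2, −78 → 20 °C; then H2O, 0 °C
Reagents that add atoms: none
Why: Lewis-acid ether cleavage: BBr3 binds each methoxy oxygen and bromide removes the methyl group by SN2, while the diaryl ether has no alkyl carbon to attack and the lactone is not opened. The temperature is kept at or below 20 °C so that the ortho-hydroxy acid does not lose CO2.

## Compound list

1 | 1,3-dimethoxy-5-pentylbenzene | CCCCCc1cc(OC)cc(OC)c1 | starting material
2 | [(2,4-dimethoxy-6-pentylphenyl)methylidene]dimethylammonium chloride | CCCCCc1cc(OC)cc(OC)c1C=[N+](C)C.[Cl-] | intermediate (not isolated)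
3 | 2,4-dimethoxy-6-pentylbenzaldehyde | CCCCCc1cc(OC)cc(OC)c1C=O | intermediate
4 | 2,4-dimethoxy-6-pentylphenyl formate | CCCCCc1cc(OC)cc(OC)c1OC=O | intermediate (not isolated)
5 | 2,4-dimethoxy-6-pentylphenol | CCCCCc1cc(OC)cc(OC)c1O | intermediate
6 | 3-fluoro-4-nitroanisole | COc1ccc([N+](=O)[O-])c(F)c1 | starting material
7 | 1,5-dimethoxy-2-(5-methoxy-2-nitrophenoxy)-3-pentylbenzene | CCCCCc1cc(OC)cc(OC)c1Oc1cc(OC)ccc1[N+](=O)[O-] | intermediate
8 | 2-(2,4-dimethoxy-6-pentylphenoxy)-4-methoxyaniline | CCCCCc1cc(OC)cc(OC)c1Oc1cc(OC)ccc1N | intermediate
9 | 2-(2,4-dimethoxy-6-pentylphenoxy)-4-methoxybenzenediazonium 4-methylbenzenesulfonate | CCCCCc1cc(OC)cc(OC)c1Oc1cc(OC)ccc1[N+]#N.Cc1ccc(S(=O)(=O)[O-])cc1 | intermediate (not isolated)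
10 | 2-(2-iodo-5-methoxyphenoxy)-1,5-dimethoxy-3-pentylbenzene | CCCCCc1cc(OC)cc(OC)c1Oc1cc(OC)ccc1I | intermediate
11 | 2-pentyloxirane (racemic) | CCCCCC1CO1 | starting material
12 | carbon monoxide | [C-]#[O+] | starting material
13 | 8-(2,4-dimethoxy-6-pentylphenoxy)-6-methoxy-3-pentyl-3,4-dihydro-1H-isochromen-1-one (racemic) | CCCCCC1Cc2cc(OC)cc(Oc3c(OC)cc(OC)cc3CCCCC)c2C(=O)O1 | intermediate
14 | 2-(2,4-dimethoxy-6-pentylphenoxy)-6-[(1E)-hept-1-en-1-yl]-4-methoxybenzoic acid | CCCCC/C=C/c1cc(OC)cc(Oc2c(OC)cc(OC)cc2CCCCC)c1C(=O)O | intermediate
15 | 8-(2,4-dimethoxy-6-pentylphenoxy)-6-methoxy-3-pentyl-1H-isochromen-1-one | CCCCCc1cc2cc(OC)cc(Oc3c(OC)cc(OC)cc3CCCCC)c2c(=O)o1 | intermediate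
16 | ({4,6-dimethoxy-3-[(6-methoxy-1-oxo-3-pentyl-1H-isochromen-8-yl)oxy]-2-pentylphenyl}methylidene)dimethylammonium chloride | CCCCCc1cc2cc(OC)cc(Oc3c(OC)cc(OC)c(C=[N+](C)C)c3CCCCC)c2c(=O)o1.[Cl-] | intermediate (not isolated)
17 | 4,6-dimethoxy-3-[(6-methoxy-1-oxo-3-pentyl-1H-isochromen-8-yl)oxy]-2-pentylbenzaldehyde | CCCCCc1cc2cc(OC)cc(Oc3c(OC)cc(OC)c(C=O)c3CCCCC)c2c(=O)o1 | intermediate
18 | 4,6-dimethoxy-3-[(6-methoxy-1-oxo-3-pentyl-1H-isochromen-8-yl)oxy]-2-pentylbenzoic acid | CCCCCc1cc2cc(OC)cc(Oc3c(OC)cc(OC)c(C(=O)O)c3CCCCC)c2c(=O)o1 | intermediate
19 | 4,6-dihydroxy-3-[(6-hydroxy-1-oxo-3-pentyl-1H-isochromen-8-yl)oxy]-2-pentylbenzoic acid | CCCCCc1cc2cc(O)cc(Oc3c(O)cc(O)c(C(=O)O)c3CCCCC)c2c(=O)o1 | target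

## Step count and least certain steps

Total step count: 11. Longest linear sequence: 11 steps (1 to 19); 6, 11 and 12 enter as purchased reactants.

Step 6 (key step). The most likely failure is loss of the required order of events. Carbon monoxide may insert into the first arylpalladium iodide or into the palladacycle before alkylation, it may aggregate the catalyst, or, if it is too scarce, the alkoxide may undergo C–O reductive elimination to a dihydrobenzofuran. The fallback uses known reaction types and sets out from 10. Iodine–magnesium exchange (iPrMgCl·LiCl, THF, −20 °C) and quenching with CO2 gives 2-(2,4-dimethoxy-6-pentylphenoxy)-4-methoxybenzoic acid F1. Carboxylate-directed palladation of the single free ortho C–H of F1 by divalent palladium (Pd(OAc)2, N-acetyl-tert-leucine, KOAc, 11, (CF3)2CHOH, 75 °C), opening of the epoxide at its CH2 terminus and lactonisation of the resulting hydroxy acid in the same flask should give the dihydroisocoumarin, returning to the route at 13.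

Step 8. The most likely failure is poor regioselectivity of the ring closure (5-exo attack on the benzylic carbon, leading toward a phthalide) or slow turnover because the carboxylate is flanked by two ortho substituents. The fallback bypasses 14 and sets out from 13. Radical bromination at C4 (N-bromosuccinimide, AIBN, PhCF3, reflux, Wohl–Ziegler type) gives 4-bromo-8-(2,4-dimethoxy-6-pentylphenoxy)-6-methoxy-3-pentyl-3,4-dihydro-1H-isochromen-1-one F2. Elimination of hydrogen bromide with Et3N then returns to the route at 15. This is the classical dehydrogenation of dihydroisocoumarins; it is held in reserve because ring C offers the bromine atom a second benzylic CH2 and an electron-rich nucleus.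

Step 9. The most likely failure is loss of site selectivity: attack at C3' between the two methoxy groups, or on ring A. The fallback sets out from 15. Ether cleavage with BBr3 (CH2Cl2, −78 → 20 °C) gives 8-(2,4-dihydroxy-6-pentylphenoxy)-6-hydroxy-3-pentyl-1H-isochromen-1-one F3. Chelation-controlled ortho-carboxylation of the ring C resorcinol with MeOMgOCO2Me (DMF, 120 °C, then HCl) then returns to the route at 19. This ending is one step shorter, but it is not the first choice: C3' lies between two hydroxyls and could compete with C1', and the basic magnesium reagent meets the lactone at high temperature.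

Step 11. The most likely failure is loss of CO2 from the electron-rich ortho-hydroxy acid in the acidic medium, or incomplete cleavage of the C6 ether, whose oxygen is conjugated with the lactone carbonyl. The fallback changes the order of events and sets out from 17. BBr3 cleaves the three ethers while the carbon is still an aldehyde, giving 4,6-dihydroxy-3-[(6-hydroxy-1-oxo-3-pentyl-1H-isochromen-8-yl)oxy]-2-pentylbenzaldehyde F4. Chlorite oxidation with sulfamic acid as hypochlorite scavenger (NaClO2, H2NSO3H, THF/H2O, 0 °C) then forms the acid in the last, mild step and returns to the route at 19.

## Further compounds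

F1 | step 6 | 2-(2,4-dimethoxy-6-pentylphenoxy)-4-methoxybenzoic acid | CCCCCc1cc(OC)cc(OC)c1Oc1cc(OC)ccc1C(=O)O
F2 | step 8 | 4-bromo-8-(2,4-dimethoxy-6-pentylphenoxy)-6-methoxy-3-pentyl-3,4-dihydro-1H-isochromen-1-one (racemic, mixture of cis and trans isomers) | CCCCCC1OC(=O)c2c(Oc3c(OC)cc(OC)cc3CCCCC)cc(OC)cc2C1Br
F3 | step 9 | 8-(2,4-dihydroxy-6-pentylphenoxy)-6-hydroxy-3-pentyl-1H-isochromen-1-one | CCCCCc1cc2cc(O)cc(Oc3c(O)cc(O)cc3CCCCC)c2c(=O)o1
F4 | step 11 | 4,6-dihydroxy-3-[(6-hydroxy-1-oxo-3-pentyl-1H-isochromen-8-yl)oxy]-2-pentylbenzaldehyde | CCCCCc1cc2cc(O)cc(Oc3c(O)cc(O)c(C=O)c3CCCCC)c2c(=O)o1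
A1 | alternative 1 | dibenzyl malonate | O=C(CC(=O)OCc1ccccc1)OCc1ccccc1
A2 | alternative 1 | 3-{[6-(benzyloxy)-1-oxo-3-pentyl-1H-isochromen-8-yl]oxy}non-3-en-2-one (alkene geometry not fixed) | CCCCCC=C(Oc1cc(OCc2ccccc2)cc2cc(CCCCC)oc(=O)c12)C(C)=O
A3 | alternative 1 | benzyl 3-{[6-(benzyloxy)-1-oxo-3-pentyl-1H-isochromen-8-yl]oxy}-4,6-dioxo-2-pentylcyclohexane-1-carboxylate (mixture of stereoisomers and enol forms) | CCCCCC1C(Oc2cc(OCc3ccccc3)cc3cc(CCCCC)oc(=O)c23)C(=O)CC(=O)C1C(=O)OCc1ccccc1
A4 | alternative 1 | 6-(benzyloxy)-8-hydroxy-3-pentyl-1H-isochromen-1-one | CCCCCc1cc2cc(OCc3ccccc3)cc(O)c2c(=O)o1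
A5 | alternative 2 | 6-(benzyloxy)-8-{[4-methoxy-2,4-bis(trimethylsilyloxy)buta-1,3-dien-1-yl]oxy}-3-pentyl-1H-isochromen-1-one | COC(O[Si](C)(C)C)=CC(O[Si](C)(C)C)=COc1cc(OCc2ccccc2)cc2cc(CCCCC)oc(=O)c12
A6 | alternative 2 | benzyl oct-2-ynoate | CCCCCC#CC(=O)OCc1ccccc1
A7 | alternative 2 | benzyl 3-{[6-(benzyloxy)-1-oxo-3-pentyl-1H-isochromen-8-yl]oxy}-4,6-dihydroxy-2-pentylbenzoate | CCCCCc1c(Oc2cc(OCc3ccccc3)cc3cc(CCCCC)oc(=O)c23)c(O)cc(O)c1C(=O)OCc1ccccc1
A8 | alternative 3 | 3-methylcyclobut-2-en-1-one | CC1=CC(=O)C1
A9 | alternative 3 | 1,5-bis(benzyloxy)-2-(ethynyloxy)-3-pentylbenzene | C#COc1c(OCc2ccccc2)cc(OCc2ccccc2)cc1CCCCC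
A10 | alternative 3 | 3-[2,4-bis(benzyloxy)-6-pentylphenoxy]-5-methylphenol | Cc1cc(O)cc(Oc2c(OCc3ccccc3)cc(OCc3ccccc3)cc2CCCCC)c1
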